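Count in equivalents of nucleophile, not in molar.

in all of them: electrophile 0.25 M; gas 19 mM (held)

| charge | nucleophile | remark | time |
|---|---|---|---|
| delta | 1.4 equiv | run made earlier |  |
| zeta | 2.2 equiv | run made earlier |  |
| ochre | 1.00 equiv |  | 1.5 h |
| red | 1.50 equiv |  | 1.5 h |

| run | time / min | electrophile / % | target / % |
|---|---|---|---|
| delta | 8.00 | 93.9 | 5.9 |
| delta | 15.0 | 90.1 | 10.4 |
| delta | 25.0 | 83.9 | 16.7 |
| delta | 30.0 | 82.0 | 18.6 |
| delta | 40.0 | 76.9 | 23.3 |
| delta | 50.0 | 73.0 | 26.5 |
| zeta | 3.00 | 96.1 | 3.6 |
| zeta | 8.00 | 91.0 | 9.4 |
| zeta | 15.0 | 83.8 | 16.2 |
| zeta | 25.0 | 75.4 | 24.7 |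
| zeta | 30.0 | 72.4 | 27.4 |
| zeta | 50.0 | 61.1 | 39.1 |

(standard deviation of a reading: 0.3 percentage points)
- at the start none of free base is dissolved
- what may be going on: electrophile + nucleophile -> acid set free + target; nucleophile + acid set free <-> protonated nucleophile; acid set free + free base <-> salt of the base; nucleophile <-> dormant form; gas <-> free base; acid set free -> by-product carried off
* part of the electrophile that has reacted at the end, ochre
* part of the electrophile that has reacted at the end, red
* what raising the equivalents of nucleophile from its lowest to its highest value here does to the part of the electrophile that has reacted (changes below 5 percentage points count as none) (it rises / it falls / no change)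

1. Define Λ, the loss per equivalent: minus ln of the fraction of electrophile left, divided by the equivalents charged. At 25.0 min, delta reads 0.125 and zeta 0.128. At 50.0 min, delta reads 0.225 and zeta 0.224.

2. Read this as one curve for both charges. Electrophile falls pseudo-first-order, with a constant that follows free nucleophile, and free nucleophile appears to fade as the same share of its charge in delta and zeta.

3. Take the means, 0.127 and 0.224. The second stretch of 25.0 min adds a fraction r = 0.768 of the first, so treat the fade as geometric. The slope at the start is then 0.577 % min⁻¹ of the electrophile per equivalent.

4. Climb the ladder, fastest first. Nucleophile fades with a half-life of 65.8 min. Electrophile in red starts with a half-life of 80.1 min. The run lasts 90.0 min. Electrophile in ochre starts at 120 min. By this reckoning, the constant halves sooner than either starting half-life passes.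

5. Extend the curve to 1.5 h: Λ at the asked time 0.336. My reckoning gives ochre 28.5% and red 39.6%.

6. The forecast says 29.5% and 41%, both above mine, and it rises. Its ground: “So the reaction is first order in nucleophile”.

7. The flask gives ochre 28.2% and red 39.2%; it rises, by 11 percentage points against the 5 points that count. The gap between red and ochre is due to the difference in equivalents of nucleophile.

    electrophile + nucleophile → acid set free + target (k = 0.0240 M⁻¹ min⁻¹)
    nucleophile + acid set free ⇌ protonated nucleophile, settled at all times (K = 28000 M⁻¹)
    acid set free + free base ⇌ salt of the base, settled at all times (K = 1.10 × 10⁵ M⁻¹)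
    nucleophile ⇌ dormant form (K = 3.00, k = 0.00330 min⁻¹)
    gas ⇌ free base, rate k5*(csat - [free base]) (kL = 0.160 min⁻¹)
    acid set free → by-product carried off (k = 0.00860 min⁻¹)

8. Turn the results back into Λ: ochre gives 0.331 and red 0.332. Red ends with 38.6% of its nucleophile free, ochre with 38.0%. With nucleophile held at its charge, red reaches 55.5%; left ten times as long, it reaches 76.4%. Depletion and the short time together keep red at 39.2%.

9. Apply Λ to the neighbour of red charged with 0.900 equiv: it gives 26.1%. The computed flask gives 25.8%.

The runs were generated by integration with made-up constants, noise included.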